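The hexasubstituted benzene ring is disconnected at C4a–C5 (chromene numbering). Its pattern is para hydroxyls at C5 and C8, methoxy at C7 beside C8, the acyl carbon at C6 beside C5, and the pyran ring fused at C4a–C8a. A squarate-derived 4-alkenyl-4-hydroxycyclobutenone stores exactly this pattern. Precursor 12 carries a dithiane-masked acyl group at C2, methoxy at C3, and hydroxyl plus a 6,6-dimethyldihydropyranyl group at C4 (cyclobutenone numbering). Heating opens the four-membered ring to a dienylketene that recloses onto the enol ether carbon, so the arene and the chroman bicycle arise in one operation. Acetylation in the same flask protects the hydroquinone. Dithiane removal, C3–C4 dehydrogenation and deacetylation complete the route.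

Key step: step 4

Remark: flemistrictin D has no stereocentre and is achiral, so there is no enantiomer to select; the stereocentres met on the way (in 6, 7, 11, 12 and 14) are racemic and all vanish.
Remark: 2,2-dimethyl-3,4-dihydro-2H-pyran 9 is taken as a catalogue building block; the other starting materials are common chemicals.

Step 1
Reactants: 1 3-phenylpropanal; 2 propane-1,3-dithiol
Product: 3 2-(2-phenylethyl)-1,3-dithiane
Conditions: BF3·OEt2 (0.1 equiv), CH2Cl2, 0 °C → rt
Reagents that add atoms: none
Why: Lewis-acid-catalysed dithioacetalisation of an unhindered aliphatic aldehyde is reliable and installs the Corey–Seebach acyl-anion handle without creating a stereocentre.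

Step 2
Reactants: 3 2-(2-phenylethyl)-1,3-dithiane; 4 dimethyl squarate
Product: 8 3-methoxy-4-[2-(2-phenylethyl)-1,3-dithian-2-yl]cyclobut-3-ene-1,2-dione, via lithiodithiane 5 (not isolated), via lithium alkoxide 6 (not isolated), via trifluoroacetate 7 (not isolated)
Conditions: n-BuLi, THF, −30 °C; cannulate into 4, THF, −78 °C; (CF3CO)2O, −78 °C; then H2O, → rt
Reagents that add atoms: water, SMILES O
Why: Corey–Seebach deprotonation gives acyl-anion equivalent 5, whose 1,2-addition to the very electrophilic squarate carbonyl and trifluoroacetylation give 7, an ester that ionises to a methoxy-stabilised cyclobutenyl cation and is hydrolysed at the C–OMe carbon next to the ketone (the standard squarate to 3-alkoxy-4-substituted cyclobutenedione sequence), while any conjugate addition–elimination would lead to the same dione 8 and the racemic carbinol centre of 6 and 7 disappears.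

Step 3
Reactants: 8 3-methoxy-4-[2-(2-phenylethyl)-1,3-dithian-2-yl]cyclobut-3-ene-1,2-dione; 9 2,2-dimethyl-3,4-dihydro-2H-pyran
Product: 12 rac-4-(6,6-dimethyl-5,6-dihydro-4H-pyran-2-yl)-4-hydroxy-3-methoxy-2-[2-(2-phenylethyl)-1,3-dithian-2-yl]cyclobut-2-en-1-one, via lithiodihydropyran 10 (not isolated), via lithium alkoxide 11 (not isolated)
Conditions: 9 (slight excess over base), t-BuLi, THF–pentane, −78 → 0 °C; cannulate into 8, THF, −78 °C; aq NH4Cl; Et3N-deactivated SiO2
Reagents that add atoms: none
Why: α-lithiation of a cyclic enol ether followed by 1,2-addition of the vinyllithium goes to the carbonyl flanked by C–OMe, because the other carbonyl is deactivated as a vinylogous ester and shielded by the dithiane, and the new carbinol centre forms as a racemate that the next step erases.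

Step 4
Reactants: 12 rac-4-(6,6-dimethyl-5,6-dihydro-4H-pyran-2-yl)-4-hydroxy-3-methoxy-2-[2-(2-phenylethyl)-1,3-dithian-2-yl]cyclobut-2-en-1-one
Product: 16 7-methoxy-2,2-dimethyl-6-[2-(2-phenylethyl)-1,3-dithian-2-yl]chroman-5,8-diyl diacetate, via dienylketene 13 (not isolated), via cyclohexadienone 14 (not isolated), via chroman-5,8-diol 15 (not isolated)
Conditions: PhMe (degassed, dilute, base-washed glass), 110 °C, Ar; cool to rt; Ac2O, Et3N, DMAP (cat.), rt → 40 °C
Reagents that add atoms: acetic anhydride, SMILES CC(=O)OC(C)=O
Why: Heating breaks the strained C1–C4 bond of 12 in a conrotatory 4π electrocyclic opening in which the donor hydroxyl turns outward (torquoselectivity), so the dihydropyranyl group turns inward and dienylketene 13 is born with its enol ether double bond beside the ketene. A thermal disrotatory 6π electrocyclisation then joins the ketene carbon (future C5) to the enol ether β-carbon (future C4a) and closes the six-membered carbocycle onto the existing pyran ring as cyclohexadienone 14, whose C4a–H enolises irreversibly to hydroquinone 15. This is the Moore rearrangement of squarate-derived 4-alkenyl-4-hydroxycyclobutenones, a well-established hydroquinone and quinone synthesis in which only the dithianyl spectator at C2 is new. No stereocentre survives, since the carbinol carbon of 12 becomes aromatic C8 and the transient C4a centre of 14 is lost on aromatisation. The substitution pattern needs no selectivity in this step because it is written into 12 (masked acyl next to the ketene carbon, methoxy next to the carbinol carbon), and the sulfur atoms could reach the ketene carbon only through a four-membered ring, so they should not compete with the 6π closure. Acetic anhydride added to the cooled, oxygen-free solution caps both phenols of 15 before air can oxidise it to the quinone, which also shields the ring from the reagents of steps 5 and 6.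

Step 5
Reactants: 16 7-methoxy-2,2-dimethyl-6-[2-(2-phenylethyl)-1,3-dithian-2-yl]chroman-5,8-diyl diacetate
Product: 17 7-methoxy-2,2-dimethyl-6-(3-phenylpropanoyl)chroman-5,8-diyl diacetate
Conditions: MeI (excess), CaCO3, MeCN–H2O (9:1), 45 °C
Reagents that add atoms: water, SMILES O
Why: Alkylative dithiane hydrolysis (S-methylation, thionium ion formation, capture by water) is non-oxidising, so the electron-rich arene, the benzylic C4–H bonds and the aryl acetates should be left alone, and relief of crowding between the two ortho substituents helps the C–S ionisation.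

Step 6
Reactants: 17 7-methoxy-2,2-dimethyl-6-(3-phenylpropanoyl)chroman-5,8-diyl diacetate
Product: 18 7-methoxy-2,2-dimethyl-6-(3-phenylpropanoyl)-2H-chromene-5,8-diyl diacetate
Conditions: DDQ (1.5 equiv), 1,4-dioxane, reflux
Reagents that add atoms: none
Why: DDQ dehydrogenation of 2,2-dimethylchromans to 2H-chromenes starts with hydride abstraction from C4, whose cation is stabilised by O1 (through C8a, ortho) and by the C7 methoxy group (para), and ends with loss of a C3 proton, while the acetates block quinone formation and the unactivated PhCH2 position reacts far more slowly.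

Step 7
Reactants: 18 7-methoxy-2,2-dimethyl-6-(3-phenylpropanoyl)-2H-chromene-5,8-diyl diacetate
Product: 19 flemistrictin D
Conditions: K2CO3, MeOH (degassed), Ar, 0 °C → rt; then 1 M HCl (degassed)
Reagents that add atoms: none
Why: Base-mediated transesterification cleaves aryl acetates much faster than anything else in 18 reacts, and exclusion of oxygen with an acidic quench keeps the liberated hydroquinone, whose C5 hydroxyl is hydrogen-bonded to the ketone, in the reduced state.

Compound list
1 | 3-phenylpropanal | O=CCCc1ccccc1 | starting material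
2 | propane-1,3-dithiol | SCCCS | starting material
3 | 2-(2-phenylethyl)-1,3-dithiane | c1ccccc1CCC1SCCCS1 | intermediate
4 | dimethyl squarate | COC1=C(OC)C(=O)C1=O | starting material
5 | 2-lithio-2-(2-phenylethyl)-1,3-dithiane | [Li]C1(CCc2ccccc2)SCCCS1 | intermediate
6 | lithium 2,3-dimethoxy-4-oxo-1-[2-(2-phenylethyl)-1,3-dithian-2-yl]cyclobut-2-en-1-olate (racemic) | [Li]OC1(C2(CCc3ccccc3)SCCCS2)C(OC)=C(OC)C1=O | intermediate
7 | 2,3-dimethoxy-4-oxo-1-[2-(2-phenylethyl)-1,3-dithian-2-yl]cyclobut-2-en-1-yl trifluoroacetate (racemic) | O=C(OC1(C2(CCc3ccccc3)SCCCS2)C(OC)=C(OC)C1=O)C(F)(F)F | intermediate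
8 | 3-methoxy-4-[2-(2-phenylethyl)-1,3-dithian-2-yl]cyclobut-3-ene-1,2-dione | COC1=C(C2(CCc3ccccc3)SCCCS2)C(=O)C1=O | intermediate
9 | 2,2-dimethyl-3,4-dihydro-2H-pyran | CC1(C)CCC=CO1 | starting material
10 | 6-lithio-2,2-dimethyl-3,4-dihydro-2H-pyran | [Li]C1=CCCC(C)(C)O1 | intermediate
11 | lithium alkoxide of 12 (racemic) | [Li]OC1(C2=CCCC(C)(C)O2)C(OC)=C(C2(CCc3ccccc3)SCCCS2)C1=O | intermediate
12 | rac-4-(6,6-dimethyl-5,6-dihydro-4H-pyran-2-yl)-4-hydroxy-3-methoxy-2-[2-(2-phenylethyl)-1,3-dithian-2-yl]cyclobut-2-en-1-one | O=C1C(C2(CCc3ccccc3)SCCCS2)=C(OC)C1(O)C1=CCCC(C)(C)O1 | intermediate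
13 | 4-(6,6-dimethyl-5,6-dihydro-4H-pyran-2-yl)-4-hydroxy-3-methoxy-2-[2-(2-phenylethyl)-1,3-dithian-2-yl]buta-1,3-dien-1-one, hydroxyl trans to the ketene arm | O=C=C(C1(CCc2ccccc2)SCCCS1)/C(OC)=C(/O)C1=CCCC(C)(C)O1 | intermediate
14 | 8-hydroxy-7-methoxy-2,2-dimethyl-6-[2-(2-phenylethyl)-1,3-dithian-2-yl]-2,3,4,4a-tetrahydro-5H-chromen-5-one (racemic at C4a) | O=C1C(C3(CCc4ccccc4)SCCCS3)=C(OC)C(O)=C2OC(C)(C)CCC12 | intermediate
15 | 7-methoxy-2,2-dimethyl-6-[2-(2-phenylethyl)-1,3-dithian-2-yl]chroman-5,8-diol | COc1c(O)c2c(c(O)c1C1(CCc3ccccc3)SCCCS1)CCC(C)(C)O2 | intermediate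
16 | 7-methoxy-2,2-dimethyl-6-[2-(2-phenylethyl)-1,3-dithian-2-yl]chroman-5,8-diyl diacetate | COc1c(OC(C)=O)c2c(c(OC(C)=O)c1C1(CCc3ccccc3)SCCCS1)CCC(C)(C)O2 | intermediate
17 | 7-methoxy-2,2-dimethyl-6-(3-phenylpropanoyl)chroman-5,8-diyl diacetate | COc1c(OC(C)=O)c2c(c(OC(C)=O)c1C(=O)CCc1ccccc1)CCC(C)(C)O2 | intermediate
18 | 7-methoxy-2,2-dimethyl-6-(3-phenylpropanoyl)-2H-chromene-5,8-diyl diacetate | COc1c(OC(C)=O)c2c(c(OC(C)=O)c1C(=O)CCc1ccccc1)C=CC(C)(C)O2 | intermediate
19 | flemistrictin D, 1-(5,8-dihydroxy-7-methoxy-2,2-dimethyl-2H-chromen-6-yl)-3-phenylpropan-1-one (achiral) | COc1c(O)c2c(c(O)c1C(=O)CCc1ccccc1)C=CC(C)(C)O2 | target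

Total step count: 7. Longest linear sequence: 7 steps (1 → 3 → 8 → 12 → 16 → 17 → 18 → 19).

Steps most likely to fail

Step 4.
- **Risk:** on heating, the free tertiary carbinol next to the enol ether may ionise or be diverted into lactone formation. The ketene may be intercepted before the 6π closure. The hydroquinone may oxidise in air before it is capped.
- **Fallback (phenol protection moved ahead of the ring expansion):** it sets out from lithium alkoxide 11. This is trapped in the flask of step 3 with chlorotriethylsilane to give the 4-(triethylsilyloxy)cyclobutenone F1. Thermolysis of F1 in toluene should follow the same electrocyclic course, since a siloxy group is also an outward-rotating donor. It delivers the oxidation-proof, purifiable 8-(triethylsilyloxy)chroman-5-ol F2. TBAF buffered with acetic acid under argon then releases 15. There the fallback rejoins the route, and acetylation proceeds as in step 4.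

Step 2.
- **Risk:** the hindered tertiary carbanion may add slowly or transfer an electron to the squarate. Sulfur participation (a 1,2-sulfur shift with ring expansion of the dithiane) may occur while 7 ionises.
- **Fallback (ketone masked as a 1,1-disubstituted alkene instead of a dithiane):** it sets out from 4.
  - Purchased 2-bromo-4-phenylbut-1-ene F3 undergoes bromine–lithium exchange with t-BuLi to give 4-phenylbut-1-en-2-yllithium F4.
  - F4 is added to 4 and treated with trifluoroacetic anhydride and water as in step 2. This gives 3-methoxy-4-(4-phenylbut-1-en-2-yl)cyclobut-3-ene-1,2-dione F5.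
  - Vinyllithium 10 adds as in step 3 to give the 2-alkenyl-4-hydroxycyclobutenone F6.
  - Thermolysis gives the 6-alkenylchroman-5,8-diol F7, which is capped in the flask as the 6-alkenylchroman diacetate F8.
  - Lemieux–Johnson cleavage of the methylene group (OsO4 cat., NaIO4, 2,6-lutidine, dioxane–water) gives 17, where the fallback rejoins the route.

Step 6.
- **Risk:** hydride abstraction from an arene damped by two acetates and an acyl group may be incomplete. The dihydrochalcone chain may be dehydrogenated in competition on prolonged heating.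
- **Fallback (halogenation–elimination instead of hydride abstraction):** it sets out from 17. Wohl–Ziegler bromination (NBS, AIBN, PhCF3, reflux) at the most electron-rich benzylic position gives the racemic 4-bromochroman diacetate F9. E2 elimination with DBU in toluene gives 18, where the fallback rejoins the route.

Further compounds
F1 | step 4 | rac-4-(6,6-dimethyl-5,6-dihydro-4H-pyran-2-yl)-3-methoxy-2-[2-(2-phenylethyl)-1,3-dithian-2-yl]-4-(triethylsilyloxy)cyclobut-2-en-1-one | CC[Si](CC)(CC)OC1(C2=CCCC(C)(C)O2)C(OC)=C(C2(CCc3ccccc3)SCCCS2)C1=O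
F2 | step 4 | 7-methoxy-2,2-dimethyl-6-[2-(2-phenylethyl)-1,3-dithian-2-yl]-8-(triethylsilyloxy)chroman-5-ol | COc1c(O[Si](CC)(CC)CC)c2c(c(O)c1C1(CCc3ccccc3)SCCCS1)CCC(C)(C)O2
F3 | step 2 | 2-bromo-4-phenylbut-1-ene (purchased) | C=C(Br)CCc1ccccc1
F4 | step 2 | 4-phenylbut-1-en-2-yllithium | [Li]C(=C)CCc1ccccc1
F5 | step 2 | 3-methoxy-4-(4-phenylbut-1-en-2-yl)cyclobut-3-ene-1,2-dione | COC1=C(C(=C)CCc2ccccc2)C(=O)C1=O
F6 | step 2 | rac-4-(6,6-dimethyl-5,6-dihydro-4H-pyran-2-yl)-4-hydroxy-3-methoxy-2-(4-phenylbut-1-en-2-yl)cyclobut-2-en-1-one | O=C1C(C(=C)CCc2ccccc2)=C(OC)C1(O)C1=CCCC(C)(C)O1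
F7 | step 2 | 7-methoxy-2,2-dimethyl-6-(4-phenylbut-1-en-2-yl)chroman-5,8-diol | COc1c(O)c2c(c(O)c1C(=C)CCc1ccccc1)CCC(C)(C)O2
F8 | step 2 | 7-methoxy-2,2-dimethyl-6-(4-phenylbut-1-en-2-yl)chroman-5,8-diyl diacetate | COc1c(OC(C)=O)c2c(c(OC(C)=O)c1C(=C)CCc1ccccc1)CCC(C)(C)O2
F9 | step 6 | rac-4-bromo-7-methoxy-2,2-dimethyl-6-(3-phenylpropanoyl)chroman-5,8-diyl diacetate | COc1c(OC(C)=O)c2c(c(OC(C)=O)c1C(=O)CCc1ccccc1)C(Br)CC(C)(C)O2
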